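(The runs are calculated with constants of no real substance; noise was put on by code.)

Which of these flasks will hold the most target at 5.0 h, which the least, and what should you leave alone until then?

| flask | substrate | enzyme | impurity | remark | time |
|---|---|---|---|---|---|
| Wednesday's | 0.10 M | 7.8 × 10⁻⁴ mol% | 0.066 µM | run made earlier |  |
| Tuesday's | 0.10 M | 7.8 × 10⁻⁴ mol% | 0.52 µM | run made earlier |  |
| Sunday's | 0.10 M | 4.8 × 10⁻⁴ mol% | 0.18 µM | run made earlier |  |
| larch | 0.10 M | 7.8 × 10⁻⁴ mol% | 0.18 µM |  | 5.0 h |
| alder | 0.20 M | 4.0 × 10⁻⁴ mol% | 0.10 µM |  | 5.0 h |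
| cedar | 0.060 M | 7.8 × 10⁻⁴ mol% | 0.50 µM |  | 5.0 h |
| birch | 0.10 M | 2.0 × 10⁻⁴ mol% | 0.18 µM |  | 5.0 h |
| ash | 0.025 M | 5.0 × 10⁻⁴ mol% | 0.80 µM |  | 5.0 h |
| maple | 0.050 M | 0.0015 mol% | 0.80 µM |  | 5.0 h |

| run | time / h | target / % |
|---|---|---|
| Wednesday's | 0.417 | 44.0 |
| Wednesday's | 1.33 | 92.0 |
| Wednesday's | 2.50 | 99.9 |
| Wednesday's | 4.00 | 99.5 |
| Tuesday's | 0.250 | 14.5 |
| Tuesday's | 0.667 | 30.5 |
| Tuesday's | 1.50 | 56.2 |
| Tuesday's | 4.00 | 93.2 |
| Sunday's | 0.417 | 22.7 |
| Sunday's | 1.33 | 56.0 |
| Sunday's | 2.50 | 83.2 |
| Sunday's | 4.00 | 96.7 |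

(readings scatter by 0.5 percentage points)

* ranking by amount of target, in percent of the substrate charged, from high to low, at 5.0 h (larch / alder / cedar / birch / ash / maple)
* the same order at 30 min (larch / alder / cedar / birch / ash / maple)
* the amount of target, in percent of the substrate charged of the flask you put first, at 5.0 h
* the amount of target, in percent of the substrate charged of the flask you put last, at 5.0 h

- what was read earlier has a scatter of 0.5 percentage points, one standard deviation

You are taking over the bench, so here is how I count. Tuesday's run and Sunday's run start from the same substrate and reach the same reading within scatter, 56.2% after 1.50 h and 56.0% after 1.33 h. Yet Tuesday's, the slower, was charged with more enzyme, 0.780 µM against 0.480 µM. Take the impurity off the enzyme, one for one, and the two times line up: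

remaining enzyme: Sunday's 0.300 µM, Tuesday's 0.260 µM, ratio 1.15

ratio of the times: 1.13

So I read the time to a given reading as going with substrate over remaining enzyme. Wednesday's run, with 0.714 µM remaining, read 99.9% after 2.50 h. Scaling from it:

larch: 0.600 µM remaining, about 2.98 h

alder: 0.700 µM remaining, about 5.10 h

When you come, larch should be through and alder just short, so I put larch first and alder second.

In ash, 6.40 impurity stand against each enzyme: this is the poison ratio, c(impurity) charged over c(enzyme) charged. Ash has the highest ratio, so I put it last. Don't wait on ash: its impurity outnumbers its enzyme, so what it makes, it makes early. Birch, cedar and maple stand at 0.900, 1.07 and 1.07, and I don't rank them by this number.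

The forecast gives alder > larch > birch > maple > cedar > ash at 5.0 h and larch > alder > maple > cedar > birch > ash at 30 min, with 100% first and 1.5% last, judging that "Alder versus larch at 5 h is effectively a tie.", and so it differs from my reckoning in first place.

The flasks give larch > alder > birch > maple > cedar > ash at 5.0 h and larch > alder > maple > cedar > birch > ash at 30 min, with larch at >99.9% and ash at 2.67%.

    substrate + enzyme → target + enzyme, rate k1*[substrate]*[enzyme]/(1 + ([substrate]/Km1) + ([target]/Kp1)) (4.64 mM, 42.2 mM, k = 11600 M⁻¹ s⁻¹)
    2 enzyme → spent catalyst A (k = 10800 M⁻¹ min⁻¹)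
    enzyme + impurity → spent catalyst B (k = 11500 M⁻¹ s⁻¹)

After 5.00 h ash holds 99.7% of its charged enzyme as spent catalyst B and 0.257% as spent catalyst A. If each enzyme charged takes one impurity, its poison ratio leaves 1 − 1/6.40 = 84.4% of the impurity over, and ash has 84% of its charge. Now take ash with 0.200 µM impurity instead: its ratio is 1.60, which leaves 37.5%. That flask ends with 38% of its impurity and 14.9% target.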